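## Retrosynthetic overview

- The terminal C=CH2 is cut last: the target comes from the aryl ketone by methylenation.
- The aryl–C(=O) bond, which joins side chain and ring, comes from a photo-Fries shift of a hydroquinone monoester; with the para position carrying OH and one ortho position carrying OMe, only one ortho carbon is free.
- That monoester comes from a chiral α-angeloyloxy acid and 3-methoxy-2-methylphenol by a new anodic para C–H acyloxylation, which brings in the second ring oxygen and fixes the ring regiochemistry.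
- The acid comes from (S)-methyl glycidate (the only stereocentre, bought), an isobutenyl Grignard reagent (C–C) and angelic acid (C–O).
- No ring is formed; the benzene ring is bought.

Assumption: (S)-methyl glycidate, the isobutenyl Grignard solution, angelic acid and 3-methoxy-2-methylphenol are taken as catalogue compounds.

## Route

Step 1
Reactants: 1 methyl (S)-oxirane-2-carboxylate; 2 (2-methylprop-1-en-1-yl)magnesium bromide
Product: 3 methyl (S)-2-hydroxy-5-methylhex-4-enoate
Conditions: 2 (1.3 equiv), CuI (10 mol%), THF, −40 °C, 1 h; then sat. aq. NH4Cl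
Reagents that add atoms: none
Why: Copper-catalysed Grignard opening (SN2) of the epoxide at its unsubstituted CH2 carbon outruns addition to the ester at −40 °C, and because the C2–O bond of 1 is never broken the (S) centre of the target is carried over unchanged from the bought glycidate.

Step 2
Reactants: 3 methyl (S)-2-hydroxy-5-methylhex-4-enoate; 4 angelic acid
Product: 6 methyl (S)-5-methyl-2-{[(Z)-2-methylbut-2-enoyl]oxy}hex-4-enoate, via mixed anhydride 5 (not isolated)
Conditions: 4 (2 equiv), 2,4,6-trichlorobenzoyl chloride (2 equiv), Et3N (2.2 equiv), toluene, rt, 2 h; then 3, 80 °C, 24 h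
Reagents that add atoms: none
Why: Yamaguchi esterification through the mixed anhydride, run without DMAP so that the (Z)-angelate does not isomerise to the tiglate; acylation on oxygen leaves the stereocentre untouched.

Step 3
Reactants: 6 methyl (S)-5-methyl-2-{[(Z)-2-methylbut-2-enoyl]oxy}hex-4-enoate
Product: 7 (S)-5-methyl-2-{[(Z)-2-methylbut-2-enoyl]oxy}hex-4-enoic acid
Conditions: Me3SnOH (6 equiv), ClCH2CH2Cl, 75 °C; then 1 M HCl wash
Reagents that add atoms: trimethyltin hydroxide, C[Sn](C)(C)O
Why: Me3SnOH-mediated ester cleavage is selective for the unhindered methyl ester under near-neutral conditions, sparing the hindered conjugated angelate and not enolising the α-centre.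

Step 4
Reactants: 7 (S)-5-methyl-2-{[(Z)-2-methylbut-2-enoyl]oxy}hex-4-enoic acid; 8 3-methoxy-2-methylphenol
Product: 9 4-hydroxy-2-methoxy-3-methylphenyl (S)-5-methyl-2-{[(Z)-2-methylbut-2-enoyl]oxy}hex-4-enoate
Conditions: undivided cell, graphite anode, Pt cathode, 5 mA cm−2, 2.2 F mol−1 (on 7); 8 (4 equiv), 2,6-lutidine (1.2 equiv), Bu4NPF6 (0.1 M), MeCN/(CF3)2CHOH 9:1, 0 °C
Reagents that add atoms: none
Why: Proposed new method: anodic dehydrogenative C–O coupling in which phenol 8 (estimated E ≈ +1.0 to +1.3 V vs SCE, below the trisubstituted alkene, the angelate and the carboxylate of 7) is oxidised by two electrons and loss of a proton to a phenoxonium ion stabilised by the fluoro alcohol, the lutidinium carboxylate of 7 traps it at the unsubstituted para carbon, and proton loss restores the arene as the monoester, whose electron-poorer acyloxy group should make it somewhat harder to oxidise than 8 so that, with 8 in excess, over-oxidation is held back (cathode: H2); para attack alone puts the ester on the oxygen next to OMe and leaves the free OH next to the methyl group, no stereocentre is formed and the α-centre of 7 is not involved; the closest known reactions are anodic nuclear acyloxylation of anisoles in carboxylate media and the anodic or hypervalent-iodine trapping of para-substituted phenols by carboxylic acids (quinol esters, spirolactones), neither shown for a para-unsubstituted phenol with a complex carboxylic acid as the limiting partner.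

Step 5
Reactants: 9 4-hydroxy-2-methoxy-3-methylphenyl (S)-5-methyl-2-{[(Z)-2-methylbut-2-enoyl]oxy}hex-4-enoate
Product: 10 (S)-1-(2,5-dihydroxy-3-methoxy-4-methylphenyl)-5-methyl-1-oxohex-4-en-2-yl (Z)-2-methylbut-2-enoate
Conditions: hν (300–310 nm, Pyrex-filtered, FEP flow coil), degassed MeCN (0.01 M), (E)-penta-1,3-diene (0.05 M), 15 °C
Reagents that add atoms: none
Why: Photo-Fries rearrangement, in which singlet-state homolysis of the ArO–C(=O) bond gives a caged aryloxyl/acyl radical pair that recombines at the only free ortho carbon (the other ortho carbon carries OMe, the para carbon OH) faster than the acyl radical loses CO, and tautomerisation gives the o-hydroxyaryl ketone; the α-stereocentre is a spectator, light above 290 nm is not absorbed by the angelate, and the diene quenches triplets that could isomerise it without affecting the singlet pathway.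

Step 6
Reactants: 10 (S)-1-(2,5-dihydroxy-3-methoxy-4-methylphenyl)-5-methyl-1-oxohex-4-en-2-yl (Z)-2-methylbut-2-enoate
Product: 11 (S)-2-(2,5-dihydroxy-3-methoxy-4-methylphenyl)-6-methylhepta-1,5-dien-3-yl (Z)-2-methylbut-2-enoate
Conditions: pre-formed Zn/CH2Br2/TiCl4 reagent (5 equiv), THF/CH2Cl2, 0 °C to rt, Ar; then aq. NaHCO3
Reagents that add atoms: dibromomethane, BrCBr
Why: Takai–Lombardo methylenation, whose non-basic gem-dimetallic CH2 reagent converts the ketone into the 1,1-disubstituted alkene without enolising the α-acyloxy centre, tolerates free OH groups at the cost of extra reagent and leaves esters alone, so the stereocentre is unchanged.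

## Compound list

1 | methyl (S)-oxirane-2-carboxylate, (S)-methyl glycidate | COC(=O)[C@@H]1CO1 | starting material
2 | (2-methylprop-1-en-1-yl)magnesium bromide | CC(C)=C[Mg]Br | starting material
3 | methyl (S)-2-hydroxy-5-methylhex-4-enoate | COC(=O)[C@@H](O)CC=C(C)C | intermediate
4 | angelic acid, (Z)-2-methylbut-2-enoic acid | C/C=C(/C)C(=O)O | starting material
5 | (Z)-2-methylbut-2-enoic 2,4,6-trichlorobenzoic anhydride | O=C(OC(=O)/C(C)=C\C)c1c(Cl)cc(Cl)cc1Cl | intermediate (not isolated)
6 | methyl (S)-5-methyl-2-{[(Z)-2-methylbut-2-enoyl]oxy}hex-4-enoate | COC(=O)[C@@H](OC(=O)/C(C)=C\C)CC=C(C)C | intermediate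
7 | (S)-5-methyl-2-{[(Z)-2-methylbut-2-enoyl]oxy}hex-4-enoic acid | OC(=O)[C@@H](OC(=O)/C(C)=C\C)CC=C(C)C | intermediate
8 | 3-methoxy-2-methylphenol | COc1cccc(O)c1C | starting material
9 | 4-hydroxy-2-methoxy-3-methylphenyl (S)-5-methyl-2-{[(Z)-2-methylbut-2-enoyl]oxy}hex-4-enoate | O=C(Oc1ccc(O)c(C)c1OC)[C@@H](OC(=O)/C(C)=C\C)CC=C(C)C | intermediate
10 | (S)-1-(2,5-dihydroxy-3-methoxy-4-methylphenyl)-5-methyl-1-oxohex-4-en-2-yl (Z)-2-methylbut-2-enoate | O=C(c1cc(O)c(C)c(OC)c1O)[C@@H](OC(=O)/C(C)=C\C)CC=C(C)C | intermediate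
11 | (S)-2-(2,5-dihydroxy-3-methoxy-4-methylphenyl)-6-methylhepta-1,5-dien-3-yl (Z)-2-methylbut-2-enoate (CNP0248710.1) | C=C(c1cc(O)c(C)c(OC)c1O)[C@H](CC=C(C)C)OC(=O)/C(C)=C\C | target

## Step count and risks

Total step count: 6. Longest linear sequence: 6 (1 → 3 → 6 → 7 → 9 → 10 → 11; 2, 4 and 8 are bought).

The three steps most likely to fail:

Step 4, the new anodic C–O coupling. Homocoupling of 8 through its phenoxyl radical, ortho attack, over-oxidation to the quinone or anodic decarboxylation of 7 could take over. The fallback uses only known chemistry, sets out from 7 and comes back at 9. Bought 2-methoxy-3-methylphenol is brominated para to the hydroxyl (NBS, MeCN, 0 °C) to 4-bromo-2-methoxy-3-methylphenol F1. F1 is esterified with 7 (EDC·HCl, cat. DMAP, CH2Cl2, 0 °C) to the bromoaryl ester F2. Miyaura borylation (B2pin2, PdCl2(dppf), KOAc, dioxane, 80 °C) gives the aryl pinacol boronate F3. Buffered oxidation (H2O2, pH 7 phosphate, THF, 0 °C) turns C–B into C–OH and gives 9.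

Step 5, the photo-Fries shift. Cage escape (free hydroquinone, decarbonylation) can lower the yield, and sensitised Z to E isomerisation of the angelate would be hard to correct. The fallback replaces the photochemical shift by a thermal cross-coupling, sets out from 7 and comes back at 10. Bought 2-methoxy-3-methylphenol is protected (MOMCl, diisopropylethylamine, CH2Cl2) as the methoxymethyl ether F4. Acid 7 is converted ((COCl)2, cat. DMF, CH2Cl2, 0 °C) into the acid chloride F5. F4 is lithiated ortho to the OMOM group (n-BuLi, TMEDA, Et2O, 0 °C), transmetalated with ZnCl2 and coupled with F5 (Pd(PPh3)4 cat., THF, 0 °C; Negishi acylation) to the MOM-protected aryl ketone F6. PPTS in MeOH (45 °C) frees the o-acylphenol F7. (KSO3)2NO in acetone/aq. KH2PO4 oxidises F7 para to the hydroxyl to the acylquinone F8. Aqueous Na2S2O4 reduces F8 to 10.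

Step 6, methylenation of a chelated, electron-rich ketone beside two free phenols. The reaction may be sluggish, or the Lewis-acidic medium may damage the acid-sensitive styrene product. The fallback sets out from 10 and comes back at 11. Both phenols are silylated (TBSOTf, 2,6-lutidine, CH2Cl2, 0 °C) to the bis-silyl ether ketone F9. F9 is methylenated with the titanium carbene source Cp2Ti(μ-CH2)(μ-Cl)AlMe2 (THF/toluene, pyridine, −40 to 0 °C) to the bis-silyl ether alkene F10. Bu4NF buffered with AcOH (THF, 0 °C) removes both silyl groups and gives 11.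

Further compounds

F1 | step 4 | 4-bromo-2-methoxy-3-methylphenol | COc1c(O)ccc(Br)c1C
F2 | step 4 | 4-bromo-2-methoxy-3-methylphenyl (S)-5-methyl-2-{[(Z)-2-methylbut-2-enoyl]oxy}hex-4-enoate | O=C(Oc1ccc(Br)c(C)c1OC)[C@@H](OC(=O)/C(C)=C\C)CC=C(C)C
F3 | step 4 | 2-methoxy-3-methyl-4-(4,4,5,5-tetramethyl-1,3,2-dioxaborolan-2-yl)phenyl (S)-5-methyl-2-{[(Z)-2-methylbut-2-enoyl]oxy}hex-4-enoate | O=C(Oc1ccc(B2OC(C)(C)C(C)(C)O2)c(C)c1OC)[C@@H](OC(=O)/C(C)=C\C)CC=C(C)C
F4 | step 5 | 2-methoxy-1-(methoxymethoxy)-3-methylbenzene | COCOc1cccc(C)c1OC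
F5 | step 5 | (S)-5-methyl-2-{[(Z)-2-methylbut-2-enoyl]oxy}hex-4-enoyl chloride | ClC(=O)[C@@H](OC(=O)/C(C)=C\C)CC=C(C)C
F6 | step 5 | (S)-1-[3-methoxy-2-(methoxymethoxy)-4-methylphenyl]-5-methyl-1-oxohex-4-en-2-yl (Z)-2-methylbut-2-enoate | O=C(c1ccc(C)c(OC)c1OCOC)[C@@H](OC(=O)/C(C)=C\C)CC=C(C)C
F7 | step 5 | (S)-1-(2-hydroxy-3-methoxy-4-methylphenyl)-5-methyl-1-oxohex-4-en-2-yl (Z)-2-methylbut-2-enoate | O=C(c1ccc(C)c(OC)c1O)[C@@H](OC(=O)/C(C)=C\C)CC=C(C)C
F8 | step 5 | (S)-1-(5-methoxy-4-methyl-3,6-dioxocyclohexa-1,4-dien-1-yl)-5-methyl-1-oxohex-4-en-2-yl (Z)-2-methylbut-2-enoate | O=C(C1=CC(=O)C(C)=C(OC)C1=O)[C@@H](OC(=O)/C(C)=C\C)CC=C(C)C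
F9 | step 6 | (S)-1-[2,5-bis(tert-butyldimethylsilyloxy)-3-methoxy-4-methylphenyl]-5-methyl-1-oxohex-4-en-2-yl (Z)-2-methylbut-2-enoate | O=C(c1cc(O[Si](C)(C)C(C)(C)C)c(C)c(OC)c1O[Si](C)(C)C(C)(C)C)[C@@H](OC(=O)/C(C)=C\C)CC=C(C)C
F10 | step 6 | (S)-2-[2,5-bis(tert-butyldimethylsilyloxy)-3-methoxy-4-methylphenyl]-6-methylhepta-1,5-dien-3-yl (Z)-2-methylbut-2-enoate | C=C(c1cc(O[Si](C)(C)C(C)(C)C)c(C)c(OC)c1O[Si](C)(C)C(C)(C)C)[C@@H](OC(=O)/C(C)=C\C)CC=C(C)C
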